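Saturday's run ended at 61.5% D after 144 h; Monday's, with twice the c_Z, ended at 76.3%. Before choosing the next flask I wrote the balance of Z, the reagent charged in the smaller amount, 37 mM against 1.6 M of X. I took that balance as closed, so c_Z stays at the charge and the D branch is pseudo-first-order in X. The ratio of D to the rest of what X has become should then scale with c_Z.

Saturday's last reading gave 0.0432 mM⁻¹ for the split per catalyst, which is that ratio divided by c_Z, taking whatever of the charge was not D as the rest. Monday's gave 0.0435 mM⁻¹, although c_X doubled as well, so I assumed c_X neutral. Friday's, at 15 °C, gave 0.0243 mM⁻¹, a slope of 1200 K against reciprocal temperature.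

| flask | X | Z | temperature | remark | time |
|---|---|---|---|---|---|
| Saturday's | 0.80 M | 37 mM | −20 °C | run made earlier |  |
| Friday's | 1.2 M | 37 mM | 15 °C | run made earlier |  |
| Monday's | 1.6 M | 74 mM | −20 °C | run made earlier |  |
| south-east | 1.6 M | 37 mM | 45 °C |  | 6.0 h |
| west | 1.6 M | 37 mM | 5 °C |  | 6.0 h |
| south | 1.6 M | 37 mM | −15 °C |  | 6.0 h |
| north-east | 1.6 M | 37 mM | 25 °C |  | 6.0 h |

| run | time / h | D / % | Q / % |
|---|---|---|---|
| Saturday's | 30.0 | 39.5 | 21.1 |
| Saturday's | 60.0 | 54.0 | 30.3 |
| Saturday's | 96.0 | 59.6 | 33.5 |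
| Saturday's | 120 | 60.5 | 34.0 |
| Saturday's | 144 | 61.5 | 34.9 |
| Friday's | 6.00 | 46.7 | 49.3 |
| Friday's | 12.0 | 46.2 | 49.7 |
| Friday's | 20.0 | 46.9 | 49.2 |
| Friday's | 25.0 | 47.3 | 49.5 |
| Monday's | 12.0 | 37.3 | 9.2 |
| Monday's | 20.0 | 51.2 | 14.0 |
| Monday's | 40.0 | 67.7 | 19.3 |
| Monday's | 72.0 | 75.2 | 21.1 |
| Monday's | 144 | 76.3 | 21.5 |

(scatter of a reading: 0.3 percentage points)

1. the best flask by share of D in all that became D or Q or E; "all alike" if 1.5 percentage points covers them all (south-east / west / south / north-east / all alike)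
2. share of D in all that became D or Q or E, south-east
3. share of D in all that became D or Q or E, west
4. share of D in all that became D or Q or E, south
5. share of D in all that became D or Q or E, north-east

South and west lie between these runs in temperature; south-east and north-east lie above them, so I did not carry the split there. At −15 °C and 37 mM it puts 59.3% of what left X into D, and at 5 °C it puts 51.0%. The asked share leaves J out, and Monday's D/Q stood at 4.05 after 12.0 h against 3.55 at the end, which I read as Q lagging behind D with J between them. Saturday's D stood at 39.5% after 30.0 h, so I expected south, at −15 °C, to be unfinished after 6.0 h and to read above my figure. Of the two flasks I had reckoned, I chose south.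

The forecast, whose figures are the asked share where mine counts J as having left X, named south, with 65% there, 50.7% west, 43.2% north-east and 37% south-east, adding “The other flasks are essentially finished.”

The best flask was south, at 65.1% against 59.6% south-east, 49.8% west and 46.3% north-east.

    X ⇌ J (K = 2.00, k = 0.00127 s⁻¹, Ea = 83.0 kJ mol⁻¹, ΔH = −50.0 kJ mol⁻¹)
    X + Z → Z + D (k = 0.0264 M⁻¹ s⁻¹, Ea = 71.0 kJ mol⁻¹)
    Z + J → Z + Q (k = 0.0543 M⁻¹ s⁻¹, Ea = 39.0 kJ mol⁻¹)
    G ⇌ D, rate k4*(cs4 - [D]) while solid is left; crystals form when [D] > cs4 (solubility = 0.140 M, k = 0.00554 s⁻¹)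
    X + D → E (k = 2.87 × 10⁻⁴ M⁻¹ s⁻¹, Ea = 75.0 kJ mol⁻¹)
    (constants at 25 °C)

At 6.00 h south held 66.4% X and 2.90% J. With that J counted, D made up 59.5% of what had left X, against the split's 59.3%. The neighbour of south charged with 15.0 mM of Z gave 53.3% as asked. With its 6.67% J counted it gave 37.6%, where the split per catalyst gives 37.1%.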